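Follow each unit of starting material to where it goes, and begin with what was charged and read.

| setting | Friday's | Saturday's | winter | autumn | spring | noon |
|---|---|---|---|---|---|---|
| starting material | 12 mM | 46 mM | 23 mM | 23 mM | 23 mM | 23 mM |
| temperature | −40 °C | −5 °C | 25 °C |  | −5 °C | −35 °C |
| remark | run made earlier | run made earlier |  | at 25 °C until 10 min, from then on at −35 °C |  |  |
| time |  |  | 50 min | 50 min | 50 min | 50 min |

- Friday's (time / min: ring / %, starting material / %): 120: 1.7, 94.9; 240: 1.6, 87.3; 360: 2.6, 83.3; 720: 5.9, 72.0; 1500: 7.3, 54.3
- Saturday's (time / min: ring / %, starting material / %): 20.0: 17.2, 23.5; 60.0: 28.8, 10.3; 120: 36.3, 4.9; 180: 44.1, 5.1; 240: 52.6, 5.8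

(each reading ± 1 percentage point)

- the earlier runs were read with a standard deviation of 1 percentage point

1. the flask that comes out highest in amount of ring, in percent of the starting material charged, or "all alike" when all lie within 1.5 percentage points (winter / autumn / spring / noon / all alike)
2. ring at the end, in percent of the starting material charged, winter
3. ring at the end, in percent of the starting material charged, autumn
4. ring at the end, in percent of the starting material charged, spring
5. ring at the end, in percent of the starting material charged, noon

Saturday's readings did not add up: at 240 min, 41.6 % of the charge stood in a form nobody read. So I let starting material leave by two routes, to ring with a steady time constant and into that unread form by meeting a partner, with a time constant that lengthens as the remaining fraction a falls.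

The bench rule carries one flask's split to the next. Saturday's run had turned 22.5 % of its loss into ring by 20.0 min. But the two routes stand in the ratio f/a, where f is the fraction at which their time constants are equal. While a stays well above f, ring is about f·ln(1/a). That read 0.120 from Friday's last reading and 0.119 from Saturday's first.

I scaled f inversely with the charge and drew its logarithm straight against inverse temperature through both runs. That gave 0.582 at 25 °C and 23 mM: this is the tie fraction, where ring and pairing take starting material equally fast. The rule's border lies here: Saturday's first reading already stood at a ratio f/a of 0.505, so its f is a rough reading, and winter and autumn start at a larger ratio of 0.582.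

Integrating the split instead gives f·ln(1 + 1/f). I assumed that a would fall close to zero in autumn's warm 10 min and that the cold would then hold the flask as it stood, so my figure was 58.2 %, above the bench rule's 22.5 %.

The forecast named winter highest, with 85 % for winter, 38 % for autumn, 22 % for spring and 1.8 % for noon: “About 20% of the consumed material becomes ring at once.” My autumn figure stood above its 38 %.

The flasks gave 94.9 % for winter, 72.5 % for autumn, 34.6 % for spring and 0.881 % for noon, so winter came highest.

    starting material → ring (k = 0.770 min⁻¹, Ea = 82.0 kJ mol⁻¹)
    2 starting material ⇌ open dimer (K = 560 L mol⁻¹, k = 24.0 L mol⁻¹ min⁻¹, Ea = 63.0 kJ mol⁻¹, ΔH = 5.00 kJ mol⁻¹)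
    (constants at 25 °C)

In autumn's warm 10.0 min, both steps ran, and starting material fell to 1.51 % while ring reached 72.5 % and open dimer 26.0 %. After the change to −35 °C, autumn read ring 72.5 % and open dimer 25.9 % at 50.0 min. My tie-fraction figure fell short of autumn's ring by 14 points, the forecast by 34 points.

Take autumn's recipe charged with 5.8 mM: the tie fraction grows to 2.31, and the same integral gives 83.1 % ring. The computed flask gave 89.5 %, with 9.84 % open dimer.

(Readings and results were computed with made-up constants; the scatter is artificial.)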